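**Retrosynthetic overview**

1. Ring C (the 7-hydroxycoumarin-8-yl unit) is opened last at its pyranone, C4–C4a and the lactone C–O, to a 2,6-dihydroxyphenyl group and propiolic acid. The arene is carried from the start as a 2,6-dimethoxyphenyl group.
2. The pyranone of ring B is cut at C3=C4 and the lactone C–O (Perkin–Oglialoro) into salicylaldehyde 11 and (coumarin-7-yloxy)acetic acid 14. Ring A comes ready-made from umbelliferone.
3. The strategy rests on the benzene ring of ring B. It has oxygen on C7 and C8a, the biaryl bond on C8 between them and the carbon C4 on C4a, which is the pattern of a 3-aryl-2,4-dihydroxybenzoate (8).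
4. That ring is cut at C5–C6 and C4a–C8a into the 2-aryl-1-methoxy-1,3-bis(trimethylsilyloxy)butadiene 5 and methyl propiolate 6. Diene 5 comes from 2,6-dimethoxyphenylacetic acid by esterification, C-acetylation and two silylations.
5. Order of ring formation: benzene of ring B (step 5), pyranone of ring B (step 11), pyranone of ring C (step 13).

Key step: step 5

Assumption: the target is drawn without an axial descriptor, so the hindered biaryl axis between rings B and C is taken as racemic or unassigned; there is no stereocentre to set.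

**Route**

Step 1
Reactants: 1 2,6-dimethoxyphenylacetic acid
Product: 2 methyl 2-(2,6-dimethoxyphenyl)acetate
Conditions: MeOH, H2SO4 (cat.), reflux
Reagents that add atoms: methanol, CO
Why: Fischer esterification of an unhindered aliphatic acid in excess methanol should go to completion and leaves the aryl methyl ethers untouched.

Step 2
Reactants: 2 methyl 2-(2,6-dimethoxyphenyl)acetate
Product: 3 methyl 2-(2,6-dimethoxyphenyl)-3-oxobutanoate
Conditions: LiN(SiMe3)2 (2.1 equiv), THF, −78 °C; AcCl, −78 to 0 °C; aq. NH4Cl
Reagents that add atoms: acetyl chloride, CC(=O)Cl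
Why: Crossed-Claisen C-acylation of the lithium ester enolate with acetyl chloride, in which the second equivalent of base holds the more acidic β-keto ester as its enolate, so proton exchange and double acylation should not interfere.

Step 3
Reactants: 3 methyl 2-(2,6-dimethoxyphenyl)-3-oxobutanoate
Product: 4 methyl (2Z)-2-(2,6-dimethoxyphenyl)-3-(trimethylsilyloxy)but-2-enoate
Conditions: Me3SiCl, Et3N, PhMe, rt to 40 °C; filtration under Ar
Reagents that add atoms: chlorotrimethylsilane, C[Si](C)(C)Cl
Why: Silyl enol ether formation by soft enolisation of the β-keto ester should give the 3-silyloxy enoate, whose alkene geometry has no consequence for the next step.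

Step 4
Reactants: 4 methyl (2Z)-2-(2,6-dimethoxyphenyl)-3-(trimethylsilyloxy)but-2-enoate
Product: 5 (1Z)-2-(2,6-dimethoxyphenyl)-1-methoxy-1,3-bis(trimethylsilyloxy)buta-1,3-diene
Conditions: LiN(iPr)2, THF, −78 °C; Me3SiCl, −78 °C to rt; hexane, filtration under Ar; used crude
Reagents that add atoms: chlorotrimethylsilane, C[Si](C)(C)Cl
Why: Kinetic γ-deprotonation of the vinylic methyl group, the only acidic C–H, gives the extended ester dienolate, and O-silylation traps it as the silyl ketene acetal, the standard preparation of 1-methoxy-1,3-bis(silyloxy)butadienes.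

Step 5
Reactants: 5 (1Z)-2-(2,6-dimethoxyphenyl)-1-methoxy-1,3-bis(trimethylsilyloxy)buta-1,3-diene; 6 methyl propiolate
Product: 8 methyl 3-(2,6-dimethoxyphenyl)-2,4-dihydroxybenzoate, via silylated cyclohexadiene cycloadduct 7 (not isolated)
Conditions: 6 (2 equiv), PhMe, 110 °C, sealed tube; then 1 M HCl, THF, rt
Reagents that add atoms: none
Why: The doubly oxygen-activated diene 5 and the ynoate 6 should combine in a normal-electron-demand Diels–Alder cycloaddition (concerted and asynchronous, or stepwise through a Michael-type zwitterion that closes to the same ring), after which acid removes the silyl groups of 7, expels methanol from the ketal carbon and lets the cyclohexadienone tautomerise to the resorcinol. The closest known reaction type is the cycloaddition of 1-methoxy-1,3-bis(silyloxy)butadienes with acetylenic esters, which gives hydroxybenzoates after acidic aromatisation; the 2-aryl substituent is the only new element. The benzene ring of ring B is closed by an intermolecular [4+2] ring closure that forms two C–C bonds, C5–C6 and C4a–C8a in the coumarin numbering of ring B. No stereocentre remains, because the ketal carbon of 7 is the only one formed and it becomes the aromatic C–OH carbon. The step needs one regiochemistry, and the substrate secures it: the unsubstituted CH2 terminus of 5 carries the largest HOMO coefficient and bonds to the β-carbon of 6, so the ester ends up next to the ketal-derived hydroxyl and the aryl group between the two hydroxyls. The aryl group sits on an internal diene carbon, twisted out of the diene plane, where it should not shield either reacting terminus.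

Step 6
Reactants: 8 methyl 3-(2,6-dimethoxyphenyl)-2,4-dihydroxybenzoate
Product: 9 methyl 3-(2,6-dimethoxyphenyl)-2-hydroxy-4-methoxybenzoate
Conditions: MeI (1.05 equiv), K2CO3 (1.1 equiv), acetone, rt
Reagents that add atoms: iodomethane, CI
Why: Williamson O-methylation under mild carbonate conditions should select the free, more acidic para-hydroxyl over the ortho-hydroxyl that is hydrogen-bonded to the ester carbonyl, as is usual for 2,4-dihydroxybenzoates.

Step 7
Reactants: 9 methyl 3-(2,6-dimethoxyphenyl)-2-hydroxy-4-methoxybenzoate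
Product: 10 2-(2,6-dimethoxyphenyl)-6-(hydroxymethyl)-3-methoxyphenol
Conditions: LiAlH4, THF, 0 °C to rt; aq. potassium sodium tartrate work-up
Reagents that add atoms: none
Why: Hydride reduction of the salicylate ester by LiAlH4 through its aluminium phenoxide should stop at the salicyl alcohol if kept cold and worked up without strong acid.

Step 8
Reactants: 10 2-(2,6-dimethoxyphenyl)-6-(hydroxymethyl)-3-methoxyphenol
Product: 11 3-(2,6-dimethoxyphenyl)-2-hydroxy-4-methoxybenzaldehyde
Conditions: activated MnO2, CH2Cl2, rt
Reagents that add atoms: none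
Why: Benzylic alcohol oxidation with activated MnO2 is selective for the aldehyde, and the hydrogen-bonded salicylaldehyde should not be oxidised further.

Step 9
Reactants: 12 umbelliferone
Product: 13 tert-butyl 2-[(2-oxo-2H-chromen-7-yl)oxy]acetate
Conditions: BrCH2CO2tBu, K2CO3, acetone, reflux
Reagents that add atoms: tert-butyl bromoacetate, CC(C)(C)OC(=O)CBr
Why: Williamson etherification of the acidic 7-hydroxyl with an α-bromo ester under carbonate conditions should leave the lactone intact.

Step 10
Reactants: 13 tert-butyl 2-[(2-oxo-2H-chromen-7-yl)oxy]acetate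
Product: 14 2-[(2-oxo-2H-chromen-7-yl)oxy]acetic acid
Conditions: CF3CO2H, CH2Cl2, rt
Reagents that add atoms: none
Why: Acidolysis of the tert-butyl ester with loss of isobutene frees the acid without the alkaline conditions that would open the coumarin lactone.

Step 11
Reactants: 11 3-(2,6-dimethoxyphenyl)-2-hydroxy-4-methoxybenzaldehyde; 14 2-[(2-oxo-2H-chromen-7-yl)oxy]acetic acid
Product: 16 8-(2,6-dimethoxyphenyl)-7-methoxy-3-[(2-oxo-2H-chromen-7-yl)oxy]-2H-chromen-2-one, via aryl ester 15 (not isolated)
Conditions: Ac2O, Et3N, 120 °C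
Reagents that add atoms: none
Why: Perkin–Oglialoro condensation, in which the activated acid acylates the phenol to ester 15, whose aryloxy-activated methylene should undergo intramolecular aldol condensation with the ortho-formyl group and dehydrate to the 3-aryloxycoumarin.

Step 12
Reactants: 16 8-(2,6-dimethoxyphenyl)-7-methoxy-3-[(2-oxo-2H-chromen-7-yl)oxy]-2H-chromen-2-one
Product: 17 8-(2,6-dihydroxyphenyl)-7-hydroxy-3-[(2-oxo-2H-chromen-7-yl)oxy]-2H-chromen-2-one
Conditions: BBr3 (8 equiv), CH2Cl2, −78 °C to rt; then ice-water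
Reagents that add atoms: none
Why: Lewis-acid ether cleavage by BBr3 (complexation, then bromide attack on methyl) should remove all three aryl methyl ethers while the diaryl ether is inert and the lactones are intact after work-up.

Step 13
Reactants: 17 8-(2,6-dihydroxyphenyl)-7-hydroxy-3-[(2-oxo-2H-chromen-7-yl)oxy]-2H-chromen-2-one
Product: 19 triumbelletin (7-hydroxy-8-(7-hydroxy-2-oxo-2H-chromen-8-yl)-3-[(2-oxo-2H-chromen-7-yl)oxy]-2H-chromen-2-one), via cis-cinnamic acid 18 (not isolated)
Conditions: propiolic acid (1.5 equiv), Pd(OAc)2 (5 mol %), CF3CO2H/CH2Cl2, rt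
Reagents that add atoms: propiolic acid, C#CC(=O)O
Why: Fujiwara-type hydroarylation, in which electrophilic divalent palladium in CF3CO2H should add the most electron-rich arene C–H (ortho to one hydroxyl and para to the other on the resorcinol ring, the two such positions being equivalent) anti across propiolic acid to give cis-cinnamic acid 18, which lactonises to ring C while the deactivated coumarin rings A and B should not compete.

**Compound list**

1 | 2,6-dimethoxyphenylacetic acid | COc1cccc(OC)c1CC(=O)O | starting material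
2 | methyl 2-(2,6-dimethoxyphenyl)acetate | COC(=O)Cc1c(OC)cccc1OC | intermediate
3 | methyl 2-(2,6-dimethoxyphenyl)-3-oxobutanoate (racemic, enolisable) | COC(=O)C(C(C)=O)c1c(OC)cccc1OC | intermediate
4 | methyl (2Z)-2-(2,6-dimethoxyphenyl)-3-(trimethylsilyloxy)but-2-enoate (geometry immaterial) | COC(=O)/C(c1c(OC)cccc1OC)=C(/C)O[Si](C)(C)C | intermediate
5 | (1Z)-2-(2,6-dimethoxyphenyl)-1-methoxy-1,3-bis(trimethylsilyloxy)buta-1,3-diene (ketene acetal geometry immaterial) | CO/C(O[Si](C)(C)C)=C(\c1c(OC)cccc1OC)C(=C)O[Si](C)(C)C | intermediate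
6 | methyl propiolate | C#CC(=O)OC | starting material
7 | methyl 5-(2,6-dimethoxyphenyl)-6-methoxy-4,6-bis(trimethylsilyloxy)cyclohexa-1,4-diene-1-carboxylate (racemic) | COC(=O)C1=CCC(O[Si](C)(C)C)=C(c2c(OC)cccc2OC)C1(OC)O[Si](C)(C)C | intermediate (not isolated)
8 | methyl 3-(2,6-dimethoxyphenyl)-2,4-dihydroxybenzoate | COC(=O)c1ccc(O)c(-c2c(OC)cccc2OC)c1O | intermediate
9 | methyl 3-(2,6-dimethoxyphenyl)-2-hydroxy-4-methoxybenzoate | COC(=O)c1ccc(OC)c(-c2c(OC)cccc2OC)c1O | intermediate
10 | 2-(2,6-dimethoxyphenyl)-6-(hydroxymethyl)-3-methoxyphenol | OCc1ccc(OC)c(-c2c(OC)cccc2OC)c1O | intermediate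
11 | 3-(2,6-dimethoxyphenyl)-2-hydroxy-4-methoxybenzaldehyde | O=Cc1ccc(OC)c(-c2c(OC)cccc2OC)c1O | intermediate
12 | umbelliferone (7-hydroxy-2H-chromen-2-one) | O=c1ccc2ccc(O)cc2o1 | starting material
13 | tert-butyl 2-[(2-oxo-2H-chromen-7-yl)oxy]acetate | CC(C)(C)OC(=O)COc1ccc2ccc(=O)oc2c1 | intermediate
14 | 2-[(2-oxo-2H-chromen-7-yl)oxy]acetic acid | OC(=O)COc1ccc2ccc(=O)oc2c1 | intermediate
15 | 2-(2,6-dimethoxyphenyl)-6-formyl-3-methoxyphenyl 2-[(2-oxo-2H-chromen-7-yl)oxy]acetate | O=Cc1ccc(OC)c(-c2c(OC)cccc2OC)c1OC(=O)COc1ccc2ccc(=O)oc2c1 | intermediate (not isolated)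
16 | 8-(2,6-dimethoxyphenyl)-7-methoxy-3-[(2-oxo-2H-chromen-7-yl)oxy]-2H-chromen-2-one | COc1ccc2cc(Oc3ccc4ccc(=O)oc4c3)c(=O)oc2c1-c1c(OC)cccc1OC | intermediate
17 | 8-(2,6-dihydroxyphenyl)-7-hydroxy-3-[(2-oxo-2H-chromen-7-yl)oxy]-2H-chromen-2-one | Oc1ccc2cc(Oc3ccc4ccc(=O)oc4c3)c(=O)oc2c1-c1c(O)cccc1O | intermediate
18 | (2Z)-3-{2,4-dihydroxy-3-[7-hydroxy-2-oxo-3-[(2-oxo-2H-chromen-7-yl)oxy]-2H-chromen-8-yl]phenyl}prop-2-enoic acid | OC(=O)/C=C\c1ccc(O)c(-c2c(O)ccc3cc(Oc4ccc5ccc(=O)oc5c4)c(=O)oc23)c1O | intermediate (not isolated)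
19 | triumbelletin, 7-hydroxy-8-(7-hydroxy-2-oxo-2H-chromen-8-yl)-3-[(2-oxo-2H-chromen-7-yl)oxy]-2H-chromen-2-one (biaryl axis racemic) | O=c1ccc2ccc(Oc3cc4ccc(O)c(-c5c(O)ccc6ccc(=O)oc56)c4oc3=O)cc2o1 | target

**Step count**

Total: 13 steps. Longest linear sequence: 11 steps (steps 1 to 8, then 11, 12 and 13); steps 9 and 10 form the two-step side branch to acid 14.

**Steps most likely to fail**

Step 5 (key cycloaddition). The crowded, moisture-sensitive diene may lose or transfer its silyl groups, or add to the ynoate in an open-chain Michael fashion, faster than the ring closes, because one substituent on the ketene acetal carbon must point into the cisoid diene. The fallback sets out from acid 1 and methyl propiolate 6 and comes back at compound 8; it builds the same benzene ring by an anionic [3+3] Michael–Claisen benzannulation that needs no silyl diene. Acid 1 would be condensed with Meldrum's acid (DCC, DMAP, CH2Cl2) to the acyl Meldrum's acid 5-[2-(2,6-dimethoxyphenyl)-1-hydroxyethylidene]-2,2-dimethyl-1,3-dioxane-4,6-dione F1, and methanolysis at reflux would give methyl 4-(2,6-dimethoxyphenyl)-3-oxobutanoate F2. With NaH (2.5 equiv) in THF, the active methylene of F2 should add to 6 to give, in the flask, the Michael adduct dimethyl (2Z)-4-[2-(2,6-dimethoxyphenyl)acetyl]pent-2-enedioate F3, whose alkene geometry equilibrates through the delocalised anion. Claisen cyclisation of the benzylic carbanion of F3 onto the enoate ester and tautomerisation would then give 8.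

Step 13 (ring C annulation). The tri-phenol may react at the wrong ring (C6 of ring B), be annulated twice, or be consumed slowly because it is acylated or precipitates in the acidic medium. The fallback sets out from triol 17 and comes back at target 19; it replaces the alkyne hydroarylation by formylation and olefination. Vilsmeier–Haack formylation of 17 (POCl3, DMF, MeCN, 0 °C to rt; then water, 50 °C) should attack the resorcinol ring para to one hydroxyl and give 2,4-dihydroxy-3-[7-hydroxy-2-oxo-3-[(2-oxo-2H-chromen-7-yl)oxy]-2H-chromen-8-yl]benzaldehyde F4. Heating F4 with Ph3P=CHCO2Et in N,N-diethylaniline at reflux would form, in the flask, ethyl (2E)-3-{2,4-dihydroxy-3-[7-hydroxy-2-oxo-3-[(2-oxo-2H-chromen-7-yl)oxy]-2H-chromen-8-yl]phenyl}prop-2-enoate F5, which should isomerise and lactonise at that temperature to 19.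

Step 7 (ester reduction with a free phenol). The benzylic oxygen may be lost through an ortho-quinone methide at the aluminate stage, giving over-reduction to the methyl compound, and the electron-rich salicyl alcohol may oligomerise on work-up. The fallback sets out from compound 9 and comes back at compound 11; it masks the phenol during the redox steps. Methylation of 9 (MeI, K2CO3, DMF, 60 °C) would give methyl 3-(2,6-dimethoxyphenyl)-2,4-dimethoxybenzoate F6. LiAlH4 reduction would give [3-(2,6-dimethoxyphenyl)-2,4-dimethoxyphenyl]methanol F7, and MnO2 oxidation would give 3-(2,6-dimethoxyphenyl)-2,4-dimethoxybenzaldehyde F8. BCl3 (CH2Cl2, −78 to 0 °C) should then cleave only the methyl ether ortho to the formyl group, through the boron chelate, to give 11.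

**Further compounds**

F1 | step 5 | 5-[2-(2,6-dimethoxyphenyl)-1-hydroxyethylidene]-2,2-dimethyl-1,3-dioxane-4,6-dione | COc1cccc(OC)c1CC(O)=C1C(=O)OC(C)(C)OC1=O
F2 | step 5 | methyl 4-(2,6-dimethoxyphenyl)-3-oxobutanoate | COC(=O)CC(=O)Cc1c(OC)cccc1OC
F3 | step 5 | dimethyl (2Z)-4-[2-(2,6-dimethoxyphenyl)acetyl]pent-2-enedioate | COC(=O)/C=C\C(C(=O)OC)C(=O)Cc1c(OC)cccc1OC
F4 | step 13 | 2,4-dihydroxy-3-[7-hydroxy-2-oxo-3-[(2-oxo-2H-chromen-7-yl)oxy]-2H-chromen-8-yl]benzaldehyde | O=Cc1ccc(O)c(-c2c(O)ccc3cc(Oc4ccc5ccc(=O)oc5c4)c(=O)oc23)c1O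
F5 | step 13 | ethyl (2E)-3-{2,4-dihydroxy-3-[7-hydroxy-2-oxo-3-[(2-oxo-2H-chromen-7-yl)oxy]-2H-chromen-8-yl]phenyl}prop-2-enoate | CCOC(=O)/C=C/c1ccc(O)c(-c2c(O)ccc3cc(Oc4ccc5ccc(=O)oc5c4)c(=O)oc23)c1O
F6 | step 7 | methyl 3-(2,6-dimethoxyphenyl)-2,4-dimethoxybenzoate | COC(=O)c1ccc(OC)c(-c2c(OC)cccc2OC)c1OC
F7 | step 7 | [3-(2,6-dimethoxyphenyl)-2,4-dimethoxyphenyl]methanol | OCc1ccc(OC)c(-c2c(OC)cccc2OC)c1OC
F8 | step 7 | 3-(2,6-dimethoxyphenyl)-2,4-dimethoxybenzaldehyde | O=Cc1ccc(OC)c(-c2c(OC)cccc2OC)c1OC
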